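Partner stands to substrate at 1.00 in the flask, and a second ratio, of two rate constants, enters the reckoning below of how far partner falls before bis adduct turns.

| flask | substrate | partner | remark | time |
|---|---|---|---|---|
| violet | 0.12 M | 0.060 M | run made earlier |  |
| ochre | 0.12 M | 0.24 M | run made earlier |  |
| green | 0.18 M | 0.12 M | run made earlier |  |
| flask | 0.12 M | 0.120 M |  | 2.5 h |

| run | time / h | bis adduct / % | substrate / % |
|---|---|---|---|
| violet | 0.250 | 4.5 | 81.5 |
| violet | 0.500 | 8.1 | 74.6 |
| violet | 1.33 | 11.2 | 66.5 |
| violet | 2.50 | 8.9 | 64.9 |
| ochre | 0.250 | 24.6 | 49.4 |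
| ochre | 0.500 | 28.0 | 34.5 |
| ochre | 1.33 | 26.0 | 22.9 |
| ochre | 2.50 | 24.2 | 21.8 |
| green | 0.250 | 10.2 | 71.9 |
| green | 0.500 | 13.7 | 63.2 |
| green | 1.33 | 13.3 | 57.1 |
| green | 2.50 | 10.9 | 54.5 |

(standard deviation of a reading: 0.5 percentage points)

- in percentages every species weighs as the substrate in it: one side product counts as two
- on the list of suspects stand: substrate + partner -> first product; partner + first product -> bis adduct; partner + bis adduct -> tris adduct; partner + tris adduct -> tetra adduct; substrate + bis adduct -> side product

* time up to 2.5 h at which bis adduct stands highest
* the amount of bis adduct, in percent of the substrate charged, at that time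

1. Over the first 0.250 h of the ochre run, substrate falls as if substrate + partner had a constant of 15.7 L mol⁻¹ h⁻¹. This is a reading, with mean partner taken as its charge less the substrate lost.

2. Fastest rung: once first product stands steady, each substrate lost costs about two partner. Partner is therefore the limiting reagent in the flask, and at that cost its charge takes substrate down to about 0.0600 M. Frozen midway at 0.0900 M, substrate gives partner a pseudo-first-order fall, and the partner half-life, ln(2) over twice the constant times frozen substrate, is 0.245 h.

3. Slow rung: the late fall of bis adduct in the violet run reads as 2.52 L mol⁻¹ h⁻¹ for substrate + bis adduct. In the flask that is a half-life of 3.05 h, slower than partner.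

4. My own reckoning: bis adduct crests when its gain, a steady share of the partner spent, equals this slow loss. The height cancels, so this gives no height. Partner then stands at 5.34% of its charge, reached at 1.03 h.

The forecast is earlier, 0.8 h, with 20.5%: “The flask should exhaust partner at about 0.8 h”.

The flask gives 21.4% at 1.02 h.

    substrate + partner → first product (k = 0.00450 L mol⁻¹ s⁻¹)
    partner + first product → bis adduct (k = 0.0180 L mol⁻¹ s⁻¹)
    partner + bis adduct → tris adduct (k = 0.00610 L mol⁻¹ s⁻¹)
    partner + tris adduct → tetra adduct (k = 0.00940 L mol⁻¹ s⁻¹)
    substrate + bis adduct → side product (k = 6.60 × 10⁻⁴ L mol⁻¹ s⁻¹)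

In the flask, bis adduct is made 4.19 times as fast as it is used up at 0.183 h, but 0.0386 times as fast at 2.50 h. The crest lies between, with partner at 5.21% of its charge against the 5.34% reckoned. After 0.250 h, about one half-life of 0.245 h, partner in the flask stands at 51.7%. A neighbour flask charged with 0.48 M of substrate has a reckoned partner half-life of 0.0489 h, and at 2.50 h it holds partner at 0%.

(The earlier runs and the new flask were computed with constants of no real substance; noise was put on by code.)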